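**Plan**
- Retrosynthesis: the furan-2(5H)-one is cut at C2–C3 and O1–C5 into CO2 and a 1-substituted cyclopropene. Lactone atoms C3 (=CH), C4 (carbinol-bearing) and C5 (CH2) are the three ring carbons of the cyclopropene; its π-bond and ca. 54 kcal/mol ring strain are what let Ni(0) stitch CO2 across the CH–CH2 σ-bond in a formal (3+2) event.
- Further cuts (chain numbered from the carbinol, C1): C1–cyclopropenyl (aldehyde + cyclopropenyllithium); C2–C3 (alkenyllithium + ethylene oxide); C4–C5 and the C3 vinylic position (anti-carbomagnesiation of propargyl alcohol, then iodination); C6–C7 and the C8 methyl (alkyne methylalumination, ethylene oxide); alkyne from dihydro-β-ionone.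
- Forward: the cyclohexene ring is bought and the chain is grown linearly from it (C15 bromide → Z-iodo allylic alcohol → β,γ-unsaturated aldehyde → cyclopropenyl carbinol). The butenolide is the only ring made, closed in the penultimate step before global desilylation.
- Stereochemistry: 7E from syn-carboalumination; 3Z from chelate-controlled anti-carbomagnesiation and stereoretentive I/Li exchange; the (R)-carbinol from Sharpless kinetic resolution of the cyclopropenyl carbinol (L-(+)-DIPT), carried unchanged through the key step.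

Key step: step 12

Remark: the 1-substituted cyclopropenes 16–20 are assumed to be kept as cold solutions and used promptly, since cyclopropenes with a free ring CH2 dimerise on storage.

**Route**

Step 1
Reactants: 1 dihydro-β-ionone
Product: 3 2-(but-3-yn-1-yl)-1,3,3-trimethylcyclohex-1-ene, via enol phosphate 2 (not isolated)
Conditions: LDA, THF, −78 °C; ClP(O)(OEt)2, −78 °C → rt; then LDA (2.3 equiv), −78 °C → rt; aq. NH4Cl
Reagents that add atoms: none
Why: Kinetic deprotonation on the CH3 side, O-phosphorylation and LDA-induced elimination of the terminal enol phosphate (methyl ketone to terminal alkyne protocol) should give the alkyne without touching the tetrasubstituted ring alkene.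

Step 2
Reactants: 3 2-(but-3-yn-1-yl)-1,3,3-trimethylcyclohex-1-ene
Product: 5 (3E)-4-methyl-6-(2,6,6-trimethylcyclohex-1-en-1-yl)hex-3-en-1-ol, via alkenylalane 4 (not isolated)
Conditions: Me3Al (2.5 equiv), Cp2ZrCl2 (0.25 equiv), CH2Cl2, 0 °C → rt; then n-BuLi, hexane/THF, −78 → 0 °C; ethylene oxide, → rt
Reagents that add atoms: trimethylaluminium C[Al](C)C; ethylene oxide C1CO1
Why: Zr-catalysed syn-methylalumination (Negishi carboalumination) puts Al at the terminus cis to the new methyl, and the derived alanate opens ethylene oxide with retention, which fixes the 7E trisubstituted alkene of the target.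

Step 3
Reactants: 5 (3E)-4-methyl-6-(2,6,6-trimethylcyclohex-1-en-1-yl)hex-3-en-1-ol
Product: 6 2-[(3E)-6-bromo-3-methylhex-3-en-1-yl]-1,3,3-trimethylcyclohex-1-ene
Conditions: CBr4, PPh3, CH2Cl2, 0 °C
Reagents that add atoms: carbon tetrabromide BrC(Br)(Br)Br
Why: Appel bromination converts the primary homoallylic alcohol into the bromide under neutral conditions that leave both alkenes in place.

Step 4
Reactants: 6 2-[(3E)-6-bromo-3-methylhex-3-en-1-yl]-1,3,3-trimethylcyclohex-1-ene; 7 propargyl alcohol
Product: 10 (2Z,5E)-2-(iodomethylidene)-6-methyl-8-(2,6,6-trimethylcyclohex-1-en-1-yl)oct-5-en-1-ol, via Grignard reagent 8 (not isolated), via magnesium chelate 9 (not isolated)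
Conditions: 6, Mg, THF, rt → 45 °C; 7 pre-treated with i-PrMgCl (1.0 equiv), THF, 0 °C; combine, CuI (10 mol %), 0 °C → rt; then I2, THF, −40 → 0 °C
Reagents that add atoms: iodine II
Why: Copper-catalysed anti-carbomagnesiation of the magnesium alkoxide of propargyl alcohol adds the alkyl group to C2 and leaves magnesium at C3 cis to the CH2O group in a five-membered chelate, so iodinolysis with retention should give the (Z)-iodide that carries the future 3Z geometry.

Step 5
Reactants: 10 (2Z,5E)-2-(iodomethylidene)-6-methyl-8-(2,6,6-trimethylcyclohex-1-en-1-yl)oct-5-en-1-ol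
Product: 11 tert-butyl{[(2Z,5E)-2-(iodomethylidene)-6-methyl-8-(2,6,6-trimethylcyclohex-1-en-1-yl)oct-5-en-1-yl]oxy}dimethylsilane
Conditions: TBSCl, imidazole, DMF, 0 °C → rt
Reagents that add atoms: tert-butyldimethylsilyl chloride CC(C)(C)[Si](C)(C)Cl
Why: Standard silylation of the primary allylic alcohol masks it for the organolithium step and for the rest of the route.

Step 6
Reactants: 11 tert-butyl{[(2Z,5E)-2-(iodomethylidene)-6-methyl-8-(2,6,6-trimethylcyclohex-1-en-1-yl)oct-5-en-1-yl]oxy}dimethylsilane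
Product: 13 (3Z,7E)-4-{[(tert-butyldimethylsilyl)oxy]methyl}-8-methyl-10-(2,6,6-trimethylcyclohex-1-en-1-yl)deca-3,7-dien-1-ol, via alkenyllithium 12 (not isolated)
Conditions: t-BuLi (2.1 equiv), Et2O, −78 °C; ethylene oxide, BF3·OEt2, −78 °C
Reagents that add atoms: ethylene oxide C1CO1
Why: Iodine–lithium exchange proceeds with retention of alkene geometry, and BF3-activated opening of ethylene oxide at −78 °C should outrun 1,4 O-to-C silyl migration (retro-Brook rearrangement), adding C1–C2 with the Z-alkene intact.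

Step 7
Reactants: 13 (3Z,7E)-4-{[(tert-butyldimethylsilyl)oxy]methyl}-8-methyl-10-(2,6,6-trimethylcyclohex-1-en-1-yl)deca-3,7-dien-1-ol
Product: 14 (3Z,7E)-4-{[(tert-butyldimethylsilyl)oxy]methyl}-8-methyl-10-(2,6,6-trimethylcyclohex-1-en-1-yl)deca-3,7-dienal
Conditions: Dess–Martin periodinane, NaHCO3, CH2Cl2, 0 °C → rt; used at once
Reagents that add atoms: none
Why: Buffered Dess–Martin oxidation gives the β,γ-unsaturated aldehyde under non-basic conditions that should avoid migration of the Z-alkene into conjugation.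

Step 8
Reactants: 15 allyl chloride
Product: 16 cyclopropene
Conditions: NaN(SiMe3)2, toluene, 110 °C; gas stream condensed into THF at −78 °C
Reagents that add atoms: none
Why: Base-induced α-elimination of allyl chloride gives vinylcarbene, which closes to cyclopropene (the standard preparative route), collected as a cold THF solution.

Step 9
Reactants: 14 (3Z,7E)-4-{[(tert-butyldimethylsilyl)oxy]methyl}-8-methyl-10-(2,6,6-trimethylcyclohex-1-en-1-yl)deca-3,7-dienal; 16 cyclopropene
Product: 18 rac-(3Z,7E)-1-(cycloprop-1-en-1-yl)-4-{[(tert-butyldimethylsilyl)oxy]methyl}-8-methyl-10-(2,6,6-trimethylcyclohex-1-en-1-yl)deca-3,7-dien-1-ol, via cyclopropenyllithium 17 (not isolated)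
Conditions: 16, LDA, THF, −78 °C; then 14, −78 °C; H2O
Reagents that add atoms: none
Why: The vinylic C–H of cyclopropene (pKa about 29, acetylide-like) is lithiated by the amide base, and the weakly basic cyclopropenyllithium should add 1,2 to the aldehyde at −78 °C faster than it enolises it; the carbinol centre is formed racemic.

Step 10
Reactants: 18 rac-(3Z,7E)-1-(cycloprop-1-en-1-yl)-4-{[(tert-butyldimethylsilyl)oxy]methyl}-8-methyl-10-(2,6,6-trimethylcyclohex-1-en-1-yl)deca-3,7-dien-1-ol
Product: 19 (1R,3Z,7E)-1-(cycloprop-1-en-1-yl)-4-{[(tert-butyldimethylsilyl)oxy]methyl}-8-methyl-10-(2,6,6-trimethylcyclohex-1-en-1-yl)deca-3,7-dien-1-ol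
Conditions: Ti(OiPr)4 (10 mol %), L-(+)-DIPT (15 mol %), t-BuOOH (0.6 equiv), 4 Å MS, CH2Cl2, −20 °C; stopped just past half conversion
Reagents that add atoms: none
Why: Sharpless kinetic resolution, precedented for cyclopropenyl carbinols: with L-(+)-DIPT the (S)-allylic alcohol should be epoxidised at the strained alkene much faster, so the (R)-alcohol is recovered, while the homoallylic alkene and the silyl ether are not substrates.

Step 11
Reactants: 19 (1R,3Z,7E)-1-(cycloprop-1-en-1-yl)-4-{[(tert-butyldimethylsilyl)oxy]methyl}-8-methyl-10-(2,6,6-trimethylcyclohex-1-en-1-yl)deca-3,7-dien-1-ol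
Product: 20 (1R,3Z,7E)-1-(cycloprop-1-en-1-yl)-1-[(tert-butyldimethylsilyl)oxy]-4-{[(tert-butyldimethylsilyl)oxy]methyl}-8-methyl-10-(2,6,6-trimethylcyclohex-1-en-1-yl)deca-3,7-diene
Conditions: TBSCl, imidazole, DMF, 0 °C → rt
Reagents that add atoms: tert-butyldimethylsilyl chloride CC(C)(C)[Si](C)(C)Cl
Why: Silylation under mild basic conditions removes the free OH (which would bind nickel or form a carbonate with CO2) without exposing the cyclopropene to acid.

Step 12
Reactants: 20 (1R,3Z,7E)-1-(cycloprop-1-en-1-yl)-1-[(tert-butyldimethylsilyl)oxy]-4-{[(tert-butyldimethylsilyl)oxy]methyl}-8-methyl-10-(2,6,6-trimethylcyclohex-1-en-1-yl)deca-3,7-diene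
Product: 23 4-[(1R,3Z,7E)-1-[(tert-butyldimethylsilyl)oxy]-4-{[(tert-butyldimethylsilyl)oxy]methyl}-8-methyl-10-(2,6,6-trimethylcyclohex-1-en-1-yl)deca-3,7-dien-1-yl]furan-2(5H)-one, via nickelalactone 21 (not isolated), via allylnickel carboxylate 22 (not isolated)
Conditions: Ni(cod)2 (10 mol %), IPr (20 mol %), CO2 (1 atm), toluene, 0 °C → rt, slow addition of 20
Reagents that add atoms: carbon dioxide O=C=O
Why: Proposed new method: Ni(0)–IPr should bind the strained cyclopropene π-bond and couple it oxidatively with CO2 so that the CO2 carbon bonds to the unsubstituted vinylic CH (the regiochemistry of Ni(0)/CO2 coupling with terminal alkynes) and nickel to the substituted carbon, giving the cyclopropane-fused nickelalactone 21; strain-driven β-carbon elimination of the CH–CH2 bond (cyclopropylmetal to allylmetal opening) then gives the six-membered allylnickel carboxylate 22, and C(sp3)–O reductive elimination releases the butenolide and Ni(0). The closest known reaction types are the Ni(0)/NHC-catalysed (2+2+2) cycloaddition of diynes with CO2 to pyrones (oxidative cyclisation with CO2, then C–O reductive elimination) and the Pd(0)-catalysed (3+2) cycloaddition of methylenecyclopropanes with CO2 to γ-lactones (strain-release C–C cleavage and allyl–O bond formation). The lactone is the only ring closed: it arises by ring contraction of the six-membered oxanickelacycle through allyl–O reductive elimination, a 5-exo-tet closure in outcome, with the cis enoate geometry fixed by the metallacycle. No stereocentre is created; the (R)-silyloxy carbinol is never part of the allyl system, and the two transient cyclopropane stereocentres of 21 are erased on ring opening. The step needs regioselectivity (CO2 at the CH terminus, cleavage of the CH–CH2 bond), which the bulky α-silyloxyalkyl group and IPr should secure, and chemoselectivity for the cyclopropene over the tri- and tetrasubstituted alkenes and the allylic silyl ether, which follows from the ring strain. Slow addition under CO2 should suppress nickel-catalysed cyclopropene dimerisation, and the OTBS group is a poor leaving group for β-oxygen elimination.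

Step 13
Reactants: 23 4-[(1R,3Z,7E)-1-[(tert-butyldimethylsilyl)oxy]-4-{[(tert-butyldimethylsilyl)oxy]methyl}-8-methyl-10-(2,6,6-trimethylcyclohex-1-en-1-yl)deca-3,7-dien-1-yl]furan-2(5H)-one
Product: 24 4-[(1R,3Z,7E)-1-hydroxy-4-(hydroxymethyl)-8-methyl-10-(2,6,6-trimethylcyclohex-1-en-1-yl)deca-3,7-dien-1-yl]furan-2(5H)-one
Conditions: HF·pyridine, pyridine, THF, 0 °C → rt
Reagents that add atoms: none
Why: Buffered HF·pyridine should cleave both the primary allylic and the secondary TBS ether without base-induced isomerisation of the butenolide or ionisation of the allylic alcohols, giving the target with the (R)-carbinol untouched.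

**Compound list**

1 | dihydro-β-ionone, 4-(2,6,6-trimethylcyclohex-1-en-1-yl)butan-2-one | CC1=C(CCC(C)=O)C(C)(C)CCC1 | starting material
2 | enol phosphate: diethyl 4-(2,6,6-trimethylcyclohex-1-en-1-yl)but-1-en-2-yl phosphate; not isolated | CC1=C(CCC(=C)OP(=O)(OCC)OCC)C(C)(C)CCC1 | intermediate
3 | 2-(but-3-yn-1-yl)-1,3,3-trimethylcyclohex-1-ene | CC1=C(CCC#C)C(C)(C)CCC1 | intermediate
4 | alkenylalane: dimethyl[(1E)-2-methyl-4-(2,6,6-trimethylcyclohex-1-en-1-yl)but-1-en-1-yl]alane; not isolated | CC1=C(CC/C(C)=C/[Al](C)C)C(C)(C)CCC1 | intermediate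
5 | (3E)-4-methyl-6-(2,6,6-trimethylcyclohex-1-en-1-yl)hex-3-en-1-ol | CC1=C(CC/C(C)=C/CCO)C(C)(C)CCC1 | intermediate
6 | 2-[(3E)-6-bromo-3-methylhex-3-en-1-yl]-1,3,3-trimethylcyclohex-1-ene | CC1=C(CC/C(C)=C/CCBr)C(C)(C)CCC1 | intermediate
7 | propargyl alcohol (prop-2-yn-1-ol) | C#CCO | starting material
8 | Grignard reagent: [(3E)-4-methyl-6-(2,6,6-trimethylcyclohex-1-en-1-yl)hex-3-en-1-yl]magnesium bromide; not isolated | CC1=C(CC/C(C)=C/CC[Mg]Br)C(C)(C)CCC1 | intermediate
9 | magnesium chelate: 1-oxa-2-magnesacyclopent-3-ene carrying the C15 chain at C4 (drawn halide-free); not isolated | CC1=C(CC/C(C)=C/CCC2=C[Mg]OC2)C(C)(C)CCC1 | intermediate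
10 | (2Z,5E)-2-(iodomethylidene)-6-methyl-8-(2,6,6-trimethylcyclohex-1-en-1-yl)oct-5-en-1-ol (I cis to CH2OH) | CC1=C(CC/C(C)=C/CC/C(=C/I)CO)C(C)(C)CCC1 | intermediate
11 | TBS ether of 10 | CC1=C(CC/C(C)=C/CC/C(=C/I)CO[Si](C)(C)C(C)(C)C)C(C)(C)CCC1 | intermediate
12 | (Z)-alkenyllithium from 11; not isolated | CC1=C(CC/C(C)=C/CC/C(=C/[Li])CO[Si](C)(C)C(C)(C)C)C(C)(C)CCC1 | intermediate
13 | (3Z,7E)-4-{[(tert-butyldimethylsilyl)oxy]methyl}-8-methyl-10-(2,6,6-trimethylcyclohex-1-en-1-yl)deca-3,7-dien-1-ol | CC1=C(CC/C(C)=C/CC/C(=C/CCO)CO[Si](C)(C)C(C)(C)C)C(C)(C)CCC1 | intermediate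
14 | (3Z,7E)-4-{[(tert-butyldimethylsilyl)oxy]methyl}-8-methyl-10-(2,6,6-trimethylcyclohex-1-en-1-yl)deca-3,7-dienal | CC1=C(CC/C(C)=C/CC/C(=C/CC=O)CO[Si](C)(C)C(C)(C)C)C(C)(C)CCC1 | intermediate
15 | allyl chloride | C=CCCl | starting material
16 | cyclopropene | C1=CC1 | intermediate
17 | cyclopropenyllithium; not isolated | [Li]C1=CC1 | intermediate
18 | racemic cyclopropenyl carbinol (3Z,7E) | CC1=C(CC/C(C)=C/CC/C(=C/CC(O)C2=CC2)CO[Si](C)(C)C(C)(C)C)C(C)(C)CCC1 | intermediate
19 | (1R,3Z,7E)-cyclopropenyl carbinol | CC1=C(CC/C(C)=C/CC/C(=C/C[C@@H](O)C2=CC2)CO[Si](C)(C)C(C)(C)C)C(C)(C)CCC1 | intermediate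
20 | (1R,3Z,7E)-bis-TBS cyclopropene | CC1=C(CC/C(C)=C/CC/C(=C/C[C@@H](O[Si](C)(C)C(C)(C)C)C2=CC2)CO[Si](C)(C)C(C)(C)C)C(C)(C)CCC1 | intermediate
21 | cyclopropane-fused five-membered nickelalactone, IPr on Ni, ring-fusion configuration not specified; not isolated | CC1=C(CC/C(C)=C/CC/C(=C/C[C@@H](O[Si](C)(C)C(C)(C)C)C23CC2C(=O)O[Ni]3=C2N(c3c(C(C)C)cccc3C(C)C)C=CN2c2c(C(C)C)cccc2C(C)C)CO[Si](C)(C)C(C)(C)C)C(C)(C)CCC1 | intermediate
22 | six-membered oxanickelacycle (σ-allyl nickel carboxylate), IPr on Ni; not isolated | CC1=C(CC/C(C)=C/CC/C(=C/C[C@@H](O[Si](C)(C)C(C)(C)C)C2=CC(=O)O[Ni](=C3N(c4c(C(C)C)cccc4C(C)C)C=CN3c3c(C(C)C)cccc3C(C)C)C2)CO[Si](C)(C)C(C)(C)C)C(C)(C)CCC1 | intermediate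
23 | bis-TBS butenolide, 4-[(1R,3Z,7E)-1-(TBSO)-4-(TBSOCH2)-8-methyl-10-(2,6,6-trimethylcyclohex-1-en-1-yl)deca-3,7-dien-1-yl]furan-2(5H)-one | CC1=C(CC/C(C)=C/CC/C(=C/C[C@@H](O[Si](C)(C)C(C)(C)C)C2=CC(=O)OC2)CO[Si](C)(C)C(C)(C)C)C(C)(C)CCC1 | intermediate
24 | 4-[(1R,3Z,7E)-1-hydroxy-4-(hydroxymethyl)-8-methyl-10-(2,6,6-trimethylcyclohex-1-en-1-yl)deca-3,7-dien-1-yl]furan-2(5H)-one | CC1=C(CC/C(C)=C/CC/C(=C/C[C@@H](O)C2=CC(=O)OC2)CO)C(C)(C)CCC1 | target

**Count and risks**

Total step count: 13. Longest linear sequence: 12 steps (steps 1–7 and 9–13; step 8 is a one-step side branch).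

Steps most likely to fail:

1. Step 12 (Proposed new method). The catalyst may be drained by nickel-mediated cyclopropene oligomerisation before CO2 is taken up, the nickelalactone may fail to open or to eliminate reductively so that nothing turns over, or β-silyloxy elimination may compete. The fallback uses known chemistry, sets out from aldehyde 14 and returns at 23. 3-Furyllithium (3-bromofuran, n-BuLi, THF, −78 °C) is added to 14 to give the racemic 3-furyl carbinol F1. Dess–Martin oxidation gives the furyl ketone F2. CBS reduction with catecholborane and the (S)-Me-oxazaborolidine (furyl as the large group) should give the (R)-furyl carbinol F3. Silylation (TBSCl, imidazole) gives the bis-silyl furan F4. Singlet-oxygen photo-oxygenation in the presence of Hünig's base at −78 °C (the base-directed oxidation of 3-alkylfurans to 4-alkyl-5-hydroxybutenolides) gives the γ-hydroxybutenolide F5. NaBH4 reduction followed by acidification closes the lactone to 23.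

2. Step 10. The rate difference between the enantiomers may be too small, or the Lewis-acidic oxidising medium may erode the slow-reacting cyclopropene. The fallback sets out from 18 and returns at 19, replacing kinetic resolution by separation of covalent diastereomers. Esterification of 18 with (S)-O-methylmandelic acid (DCC, cat. DMAP, CH2Cl2, 0 °C) gives the mandelate of the (R)-carbinol F6 and the mandelate of the (S)-carbinol F7. These are separated by chromatography and assigned by the mandelate NMR model. Methanolysis of F6 (K2CO3, MeOH, 0 °C) returns 19.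

3. Step 6. The (Z)-γ-silyloxy alkenyllithium may undergo 1,4 O-to-C silyl migration (retro-Brook rearrangement) or be protonated before it opens the epoxide. The fallback sets out from 11 and returns at 13 without an organolithium. Suzuki–Miyaura coupling of 11 with vinylboronic acid pinacol ester (Pd(dppf)Cl2, K2CO3, THF/H2O) gives, with retention, the (Z)-1,3-diene F8. Chemoselective hydroboration of its terminal vinyl group with 9-BBN gives the B-alkyl borane F9, and NaOH/H2O2 oxidation gives 13.

**Further compounds**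

F1 | step 12 | racemic 3-furyl carbinol from 14 | CC1=C(CC/C(C)=C/CC/C(=C/CC(O)c2ccoc2)CO[Si](C)(C)C(C)(C)C)C(C)(C)CCC1
F2 | step 12 | 3-furyl ketone | CC1=C(CC/C(C)=C/CC/C(=C/CC(=O)c2ccoc2)CO[Si](C)(C)C(C)(C)C)C(C)(C)CCC1
F3 | step 12 | (R)-3-furyl carbinol | CC1=C(CC/C(C)=C/CC/C(=C/C[C@@H](O)c2ccoc2)CO[Si](C)(C)C(C)(C)C)C(C)(C)CCC1
F4 | step 12 | (R)-bis-TBS 3-substituted furan | CC1=C(CC/C(C)=C/CC/C(=C/C[C@@H](O[Si](C)(C)C(C)(C)C)c2ccoc2)CO[Si](C)(C)C(C)(C)C)C(C)(C)CCC1
F5 | step 12 | 5-hydroxy-4-substituted furan-2(5H)-one (γ-hydroxybutenolide, hemiacetal epimers) | CC1=C(CC/C(C)=C/CC/C(=C/C[C@@H](O[Si](C)(C)C(C)(C)C)C2=CC(=O)OC2O)CO[Si](C)(C)C(C)(C)C)C(C)(C)CCC1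
F6 | step 10 | (S)-O-methylmandelate of the (R)-carbinol | CC1=C(CC/C(C)=C/CC/C(=C/C[C@@H](OC(=O)[C@@H](OC)c2ccccc2)C2=CC2)CO[Si](C)(C)C(C)(C)C)C(C)(C)CCC1
F7 | step 10 | (S)-O-methylmandelate of the (S)-carbinol | CC1=C(CC/C(C)=C/CC/C(=C/C[C@H](OC(=O)[C@@H](OC)c2ccccc2)C2=CC2)CO[Si](C)(C)C(C)(C)C)C(C)(C)CCC1
F8 | step 6 | (Z)-1,3-diene, TBS ether of (2Z,5E)-2-allylidene-6-methyl-8-(2,6,6-trimethylcyclohex-1-en-1-yl)oct-5-en-1-ol | CC1=C(CC/C(C)=C/CC/C(=C/C=C)CO[Si](C)(C)C(C)(C)C)C(C)(C)CCC1
F9 | step 6 | B-alkyl-9-borabicyclo[3.3.1]nonane from F8 | CC1=C(CC/C(C)=C/CC/C(=C/CCB2C3CCCC2CCC3)CO[Si](C)(C)C(C)(C)C)C(C)(C)CCC1
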